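The elm run at 65 °C and the ash run at 76 °C give us the clock we need to compare teal and ochre.

| setting | elm | ash | teal | ochre |
|---|---|---|---|---|
| starting material | 0.014 M | 0.022 M | 0.010 M | 0.010 M |
| temperature | 65 °C | 76 °C |  |  |
| remark | run made earlier | run made earlier | at 80 °C until 2.0 h, from then on at 60 °C | at 80 °C throughout |
| time |  |  | 10 h | 6.0 h |

| elm: time / h | elm: product / % | ash: time / h | ash: product / % |
|---|---|---|---|
| 2.00 | 15.6 | 2.00 | 46.7 |
| 3.00 | 22.9 | 4.00 | 72.0 |
| 6.00 | 40.8 | 6.00 | 84.3 |
| 10.0 | 59.3 | 8.00 | 91.9 |
| 20.0 | 82.3 | 10.0 | 96.1 |

(readings scatter by 0.5 percentage points)

- amounts and yields of product count crystals too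
- given per volume of solution although it is solid: crystals
- steps under discussion: starting material -> product; crystals <-> product

1. the winner by amount of product, in percent of the starting material charged; "neither" if no more than 2 percentage points parts them (teal / ochre / neither)
2. how much product is there at the end, in percent of the starting material charged: teal
3. how much product is there at the end, in percent of the starting material charged: ochre

We take [starting material] as what the product, crystals counted, has not yet taken. In the ash run the logarithm of charged over remaining [starting material], divided by time, gives 0.315 h⁻¹ at 2.00 h and 0.314 h⁻¹ at 8.00 h, so we treat the step as first order and carry its constants to the charge of 0.010 M. Pooling two readings per run, we read 0.0868 h⁻¹ for elm and 0.316 h⁻¹ for ash, and the two give an activation temperature of 13900 K.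

By that reading, an hour at 60 °C is worth 0.0948 of an hour at 80 °C. So we count hot hours, the time at 80 °C that turns over as much starting material as the programme does (the equivalent time at a reference temperature). For teal they are the first 2.0 h plus a correction for the 8.00 h at 60 °C, in sum 2.76 h, while ochre has 6.0 h.

The first way uses the first-order law with 0.495 h⁻¹ at 80 °C, and it gives 74.4% for teal and 94.9% for ochre. The second way uses no law of time. We turn hot hours into ash hours, 4.32 h and 9.41 h, and read the ash table along straight lines between readings, which gives 74.0% and 94.9%.

Both ways share the temperature factor, so their agreement tests the time law and not that factor. They part by 0.40 percentage points on teal, less than the scatter of 0.5 points, and the straight line is the one that cheats, since a chord runs under a curve that is flattening. We commit to the first way, with ochre ahead.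

The forecast, close to our figures, says 74.5% for teal, 94.9% for ochre and ochre as winner, on the ground that “Cooling costs teal much more than its extra time recovers”.

The flasks give 74.7% for teal and 95.0% for ochre, so ochre wins.

    starting material → product (k = 0.00830 min⁻¹, Ea = 115 kJ mol⁻¹)
    crystals ⇌ product, rate k2*(cs2 - [product]) while solid is left; crystals form when [product] > cs2 (solubility = 0.190 mM, k = 0.160 min⁻¹)
    (constants at 80 °C)

Teal held 63.1% of product at its change of temperature, after 2.00 h, and the cold stretch added 12 points, the yield of 0.760 h out of a hot time of 2.76 h. Teal stopped at 4.0 h has a hot time of 2.19 h, which reckons to 66.2%, and that flask stood at 66.4%.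

Readings and results come from a simulation with made-up constants; scatter was added.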